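Numbering: indane C1 (carries =CH–ring A, 4-hydroxy-3-methoxyphenyl), C2 (ring C, 3,5-dihydroxyphenyl), C3 (ring B, 2,4-dihydroxyphenyl), benzo ring C3a–C7a with OH on C4 and C6.
Cuts: the C1=CH alkene is traced back to a ketone on the exocyclic carbon. C1–C2 and C2–C3 are then cut together, which releases C2 with ring C as a benzylic sulfonium ylide. The rest is cut at C3–C3a (aryllithium + ring B aldehyde) and at C1–C(=O) (dithiane anion + benzyl bromide).
Enabling feature: ring B has a hydroxyl para to C3, so C3 can become the exocyclic carbon of a para-quinone methide. C1 lies between the benzo ring and the ketone and is an enolate carbon. C2 can therefore bond first as a nucleophile to C3 and then, with the sulfide as leaving group, as an electrophile to C1.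
Forward order: ring A dithiane + benzo-ring benzyl bromide, then ring B aldehyde, ketone release and sulfone. The five-membered ring is the only ring formed and closes in the annulation. Reduction, non-acidic dehydration and deallylation finish the route.
Stereochemistry: C2 comes from the open face of the (2S,5S)-2,5-dimethylthiolanium benzylide and the invertive closure, and C3 from the trans-selective closure. C1 is labile and ends sp2. The E geometry follows from avoidance of the C7–H contact.
Protection: all phenols except O-4 of ring B travel as allyl ethers. The acidic sulfone step then harms nothing, and the acid-sensitive alkylidene indane is unveiled under neutral zerovalent-palladium catalysis.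

Key step: step 16

Assumption: the sense of induction is extrapolated from the known epoxidation of aromatic aldehydes by the benzylide of the same thiolane, where the (2R,5R)-sulfide leads to (S,S)-oxiranes. Here C1 takes the place of the oxirane oxygen and C3 that of the aldehyde carbon, and the arrangement needed at C2 is the mirror image, hence the (2S,5S)-sulfide. If the sense proves opposite, the equally commercial (2S,5S)-diol is used in step 12 with no other change.

Step 1
Reactants: 1 3,5-dihydroxybenzyl alcohol
Product: 2 3,5-bis(allyloxy)benzyl alcohol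
Conditions: allyl bromide (2.2 equiv), K2CO3, acetone, reflux
Reagents that add atoms: allyl bromide, C=CCBr
Why: Williamson ether synthesis; K2CO3 deprotonates only the two phenols, so the benzylic alcohol stays free for both later uses of 2.

Step 2
Reactants: 2 3,5-bis(allyloxy)benzyl alcohol
Product: 3 2-bromo-3,5-bis(allyloxy)benzyl alcohol
Conditions: NBS (1.0 equiv), CH2Cl2, 0 °C, dark
Reagents that add atoms: N-bromosuccinimide, O=C1CCC(=O)N1Br
Why: Electrophilic aromatic bromination; the position next to the CH2OH group is para to one allyloxy group, ortho to the other and less crowded than the site between the two oxygens, and this ring reacts far faster than the electron-poor allyl double bonds.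

Step 3
Reactants: 3 2-bromo-3,5-bis(allyloxy)benzyl alcohol
Product: 4 2-bromo-3,5-bis(allyloxy)benzyl bromide
Conditions: CBr4, PPh3, CH2Cl2, 0 °C
Reagents that add atoms: carbon tetrabromide, BrC(Br)(Br)Br
Why: Appel reaction; the primary benzylic alcohol is exchanged for bromide under neutral conditions that leave the allyl ethers and the aryl bromide alone.

Step 4
Reactants: 5 vanillin (4-hydroxy-3-methoxybenzaldehyde)
Product: 6 4-allyloxy-3-methoxybenzaldehyde
Conditions: allyl bromide, K2CO3, acetone, reflux
Reagents that add atoms: allyl bromide, C=CCBr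
Why: Williamson ether synthesis on the single phenol of ring A.

Step 5
Reactants: 6 4-allyloxy-3-methoxybenzaldehyde
Product: 7 2-(4-allyloxy-3-methoxyphenyl)-1,3-dithiane
Conditions: propane-1,3-dithiol, BF3·OEt2 (cat.), CH2Cl2, 0 °C
Reagents that add atoms: propane-1,3-dithiol, SCCCS
Why: Lewis acid-catalysed dithioacetalisation of an aromatic aldehyde, fast at 0 °C and harmless to aryl allyl and methyl ethers.

Step 6
Reactants: 7 2-(4-allyloxy-3-methoxyphenyl)-1,3-dithiane; 4 2-bromo-3,5-bis(allyloxy)benzyl bromide
Product: 9 2-(4-allyloxy-3-methoxyphenyl)-2-[2-bromo-3,5-bis(allyloxy)benzyl]-1,3-dithiane, via 2-lithiodithiane 8 (not isolated)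
Conditions: n-BuLi, THF, −78 °C; then 4, −78 °C → 0 °C
Reagents that add atoms: none
Why: Corey–Seebach umpolung alkylation joins the future carbonyl carbon to C1; the stabilised dithianyl anion attacks only the benzylic bromide and does not exchange with the aryl bromide.

Step 7
Reactants: 10 2,4-dihydroxybenzaldehyde
Product: 11 2-hydroxy-4-(tetrahydropyran-2-yloxy)benzaldehyde (racemic acetal)
Conditions: 3,4-dihydro-2H-pyran, pyridinium p-toluenesulfonate (cat.), CH2Cl2, rt
Reagents that add atoms: 3,4-dihydro-2H-pyran, C1=COCCC1
Why: Acid-catalysed acetalisation (THP ether formation); the 2-hydroxyl is locked in a hydrogen bond to the aldehyde, so only O-4 reacts.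

Step 8
Reactants: 11 2-hydroxy-4-(tetrahydropyran-2-yloxy)benzaldehyde
Product: 12 2-allyloxy-4-(tetrahydropyran-2-yloxy)benzaldehyde
Conditions: allyl bromide, K2CO3, DMF, rt
Reagents that add atoms: allyl bromide, C=CCBr
Why: Williamson ether synthesis on the remaining phenol; the THP acetal is stable to base, so O-2 and O-4 of ring B end up differentiated.

Step 9
Reactants: 9 2-(4-allyloxy-3-methoxyphenyl)-2-[2-bromo-3,5-bis(allyloxy)benzyl]-1,3-dithiane; 12 2-allyloxy-4-(tetrahydropyran-2-yloxy)benzaldehyde
Product: 14 {2,4-bis(allyloxy)-6-[[2-(4-allyloxy-3-methoxyphenyl)-1,3-dithian-2-yl]methyl]phenyl}[2-allyloxy-4-(tetrahydropyran-2-yloxy)phenyl]methanol (racemic diastereomer mixture), via aryllithium 13 (not isolated)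
Conditions: n-BuLi (1.05 equiv), THF, −78 °C; then 12; then H2O
Reagents that add atoms: none
Why: Bromine–lithium exchange followed by 1,2-addition of the aryllithium to the aldehyde forms C3–C3a; the fully substituted dithiane offers neither an acidic proton nor an electrophilic carbon, exchange at −78 °C is faster than any attack of n-BuLi on the allyl ethers, and the new carbinol centre need not be controlled because it is erased in step 16.

Step 10
Reactants: 14 the diarylcarbinol dithiane
Product: 15 1-(4-allyloxy-3-methoxyphenyl)-2-{3,5-bis(allyloxy)-2-[[2-allyloxy-4-(tetrahydropyran-2-yloxy)phenyl](hydroxy)methyl]phenyl}ethan-1-one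
Conditions: MeI (excess), CaCO3, MeCN–H2O 9:1, 40 °C
Reagents that add atoms: water, O
Why: Alkylative dithiane hydrolysis (S-methylation, then capture of the ring A-stabilised thionium ion by water) frees the ketone without oxidant, halogenating agent or heavy metal, so the electron-rich rings, the allyl ethers, the carbinol and, thanks to the CaCO3 buffer, the THP acetal persist.

Step 11
Reactants: 15 the hydroxy ketone
Product: 16 racemic 1-(4-allyloxy-3-methoxyphenyl)-2-{3,5-bis(allyloxy)-2-[(2-allyloxy-4-hydroxyphenyl)(4-methylphenylsulfonyl)methyl]phenyl}ethan-1-one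
Conditions: p-toluenesulfinic acid (3 equiv), CH2Cl2, 0 °C → rt
Reagents that add atoms: p-toluenesulfinic acid, Cc1ccc(S(=O)O)cc1
Why: SN1-type exchange of a diarylcarbinol for a sulfone with a sulfinic acid: the C3–O bond, whether the hydroxyl is free or engaged with the neighbouring ketone, ionises to a cation stabilised by four oxygen donors and the soft sulfur of the sulfinate captures it, the same acid exchanges the far more labile aryl THP acetal and so frees O-4 of ring B, and aryl allyl ethers are inert to an acid of this strength.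

Step 12
Reactants: 17 (2R,5R)-hexane-2,5-diol
Product: 18 (2R,5R)-hexane-2,5-diyl dimethanesulfonate
Conditions: MsCl, Et3N, CH2Cl2, −20 °C → 0 °C
Reagents that add atoms: methanesulfonyl chloride, CS(=O)(=O)Cl
Why: Sulfonate ester formation takes place at oxygen and leaves both stereocentres untouched.

Step 13
Reactants: 18 (2R,5R)-hexane-2,5-diyl dimethanesulfonate
Product: 19 (2S,5S)-2,5-dimethylthiolane
Conditions: Na2S·9H2O, DMSO, rt; distillation
Reagents that add atoms: sodium sulfide, [Na+].[Na+].[S-2]
Why: Twofold SN2 displacement by sulfide closes the thiolane with inversion at both carbons, which turns the (R,R) series into the (S,S)-sulfide.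

Step 14
Reactants: 2 3,5-bis(allyloxy)benzyl alcohol
Product: 20 3,5-bis(allyloxy)benzyl bromide
Conditions: CBr4, PPh3, CH2Cl2, 0 °C
Reagents that add atoms: carbon tetrabromide, BrC(Br)(Br)Br
Why: Appel reaction, as in step 3, on the unbrominated alcohol gives the ring C electrophile.

Step 15
Reactants: 19 (2S,5S)-2,5-dimethylthiolane; 20 3,5-bis(allyloxy)benzyl bromide
Product: 21 (2S,5S)-1-[3,5-bis(allyloxy)benzyl]-2,5-dimethylthiolanium tetrafluoroborate
Conditions: AgBF4, CH2Cl2, 0 °C → rt, dark
Reagents that add atoms: silver tetrafluoroborate, [Ag+].F[B-](F)(F)F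
Why: S-alkylation of a sulfide driven by precipitation of AgBr; the two lone pairs of the twofold-symmetric sulfide are equivalent, so a single salt forms, and the BF4 counter-ion cannot regenerate a benzylic halide.

Step 16
Reactants: 16 the racemic keto sulfone; 21 the thiolanium tetrafluoroborate
Product: 25 (1S,2R,3S)-1-(4-allyloxy-3-methoxybenzoyl)-4,6-bis(allyloxy)-3-(2-allyloxy-4-hydroxyphenyl)-2-[3,5-bis(allyloxy)phenyl]indane (all-trans), via benzylide 22 (not isolated), via para-quinone methide 23 (not isolated), via zwitterion 24 (not isolated)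
Conditions: 21 (1.5 equiv), Cs2CO3 (5 equiv), 4 Å MS, MeCN–CH2Cl2, −20 °C, 30 min; 16 added over 2 h; −20 °C → rt, argon
Reagents that add atoms: none
Why: Proposed new method: Cs2CO3 turns 21 into benzylide 22 and deprotonates the ring B phenol of 16, which expels toluenesulfinate to give para-quinone methide 23; C2 of 22 adds to C3 (1,6-addition) to give zwitterion 24, the C1 methylene (about as acidic as the phenol) passes its proton on, and the enolate carbon C1 displaces the thiolane from C2. The closest known reaction type is the (4+1) annulation of sulfonium ylides with ortho-hydroxyphenyl or ortho-sulfonamidophenyl para-quinone methides, where oxygen or nitrogen instead of an enolate carbon closes the ring. The one ring closure is 5-(enolexo)-exo-tet and inverts C2. C2 is set by the ylide face that the thiolane methyl groups leave open together with that inversion, C3 by the fact that only the zwitterion leading to trans aryl groups closes readily while the other can revert, and C1 by base equilibration to the all-trans ketone (it is erased later). The step needs C2–C3 bonding to outrun O-attack of the enolate on C3, and C1–C2 closure to outrun ipso attack of ring B on C2 (which by double inversion would lead to the antipode), closure through O-2 of ring B and intermolecular benzylation of the enolate. Slow addition of 16 to an excess of preformed ylide, the allyl cap on O-2, the non-nucleophilic counter-ion and the much higher carbon nucleophilicity of the enolate serve this, and O-attack on C3 should be reversible because the enolate is a phenoxide-like leaving group pushed out by the ring B phenoxide.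

Step 17
Reactants: 25 the all-trans phenol ketone
Product: 26 (1S,2R,3S)-1-(4-allyloxy-3-methoxybenzoyl)-4,6-bis(allyloxy)-3-[2,4-bis(allyloxy)phenyl]-2-[3,5-bis(allyloxy)phenyl]indane
Conditions: allyl bromide, K2CO3, acetone, 40 °C
Reagents that add atoms: allyl bromide, C=CCBr
Why: Williamson ether synthesis; the phenoxide is alkylated much faster than the hindered tertiary C1 position, and any epimerisation at C1 is without consequence.

Step 18
Reactants: 26 the hepta-O-allyl ketone
Product: 27 (4-allyloxy-3-methoxyphenyl){(1S,2R,3S)-4,6-bis(allyloxy)-3-[2,4-bis(allyloxy)phenyl]-2-[3,5-bis(allyloxy)phenyl]indan-1-yl}methanol (carbinol epimers)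
Conditions: NaBH4, THF–MeOH, 0 °C → rt
Reagents that add atoms: none
Why: Hydride reduction of the aryl ketone; the configuration of the new carbinol carbon is irrelevant because it becomes sp2 in the next step, and C2 and C3 carry no acidic hydrogen.

Step 19
Reactants: 27 the carbinol
Product: 28 (1E,2S,3S)-1-(4-allyloxy-3-methoxybenzylidene)-4,6-bis(allyloxy)-3-[2,4-bis(allyloxy)phenyl]-2-[3,5-bis(allyloxy)phenyl]indane
Conditions: Ph2S[OC(CF3)2Ph]2, CH2Cl2, 0 °C → rt
Reagents that add atoms: none
Why: Sulfurane-mediated dehydration through an alkoxysulfonium intermediate under non-acidic conditions; C1–H is the only β-hydrogen, so the double bond can only form between C1 and the exocyclic carbon, the E isomer is favoured because ring A avoids C7–H, and Friedel–Crafts capture of any cationic character by ring C is blocked because the C1 side chain is trans to ring C and a trans-fused bicyclo[3.3.0] system would result.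

Step 20
Reactants: 28 the hepta-O-allyl alkylidene indane
Product: 29 target, (1E,2S,3S)-2-(3,5-dihydroxyphenyl)-3-(2,4-dihydroxyphenyl)-1-(4-hydroxy-3-methoxybenzylidene)indane-4,6-diol
Conditions: Pd(PPh3)4 (10 mol %), morpholine (excess), THF, rt, argon
Reagents that add atoms: none
Why: Tsuji–Trost-type deallylation; zerovalent palladium ionises each aryl allyl ether to a π-allyl complex that morpholine intercepts, under neutral conditions that leave the aryl methyl ether and both stereocentres alone and spare the exocyclic alkene, which acid would shift into the ring or cyclise onto ring C.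

Compound list
1 | 3,5-dihydroxybenzyl alcohol | OCc1cc(O)cc(O)c1 | starting material
2 | 3,5-bis(allyloxy)benzyl alcohol | OCc1cc(OCC=C)cc(OCC=C)c1 | intermediate
3 | 2-bromo-3,5-bis(allyloxy)benzyl alcohol | OCc1cc(OCC=C)cc(OCC=C)c1Br | intermediate
4 | 2-bromo-3,5-bis(allyloxy)benzyl bromide | BrCc1cc(OCC=C)cc(OCC=C)c1Br | intermediate
5 | vanillin | COc1cc(C=O)ccc1O | starting material
6 | 4-allyloxy-3-methoxybenzaldehyde | COc1cc(C=O)ccc1OCC=C | intermediate
7 | 2-(4-allyloxy-3-methoxyphenyl)-1,3-dithiane | COc1cc(C2SCCCS2)ccc1OCC=C | intermediate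
8 | 2-lithio-2-(4-allyloxy-3-methoxyphenyl)-1,3-dithiane (not isolated) | COc1cc(C2([Li])SCCCS2)ccc1OCC=C | intermediate
9 | 2-(4-allyloxy-3-methoxyphenyl)-2-[2-bromo-3,5-bis(allyloxy)benzyl]-1,3-dithiane | COc1cc(C2(Cc3cc(OCC=C)cc(OCC=C)c3Br)SCCCS2)ccc1OCC=C | intermediate
10 | 2,4-dihydroxybenzaldehyde | O=Cc1ccc(O)cc1O | starting material
11 | 2-hydroxy-4-(tetrahydropyran-2-yloxy)benzaldehyde | O=Cc1ccc(OC2CCCCO2)cc1O | intermediate
12 | 2-allyloxy-4-(tetrahydropyran-2-yloxy)benzaldehyde | O=Cc1ccc(OC2CCCCO2)cc1OCC=C | intermediate
13 | aryllithium from 9 (not isolated) | COc1cc(C2(Cc3cc(OCC=C)cc(OCC=C)c3[Li])SCCCS2)ccc1OCC=C | intermediate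
14 | diarylcarbinol dithiane (racemic diastereomer mixture) | COc1cc(C2(Cc3cc(OCC=C)cc(OCC=C)c3C(O)c3ccc(OC4CCCCO4)cc3OCC=C)SCCCS2)ccc1OCC=C | intermediate
15 | hydroxy ketone | COc1cc(C(=O)Cc2cc(OCC=C)cc(OCC=C)c2C(O)c2ccc(OC3CCCCO3)cc2OCC=C)ccc1OCC=C | intermediate
16 | racemic keto sulfone with free O-4 on ring B (annulation precursor) | COc1cc(C(=O)Cc2cc(OCC=C)cc(OCC=C)c2C(c2ccc(O)cc2OCC=C)S(=O)(=O)c2ccc(C)cc2)ccc1OCC=C | intermediate
17 | (2R,5R)-hexane-2,5-diol | C[C@@H](O)CC[C@@H](C)O | starting material
18 | (2R,5R)-hexane-2,5-diyl dimethanesulfonate | C[C@@H](OS(C)(=O)=O)CC[C@@H](C)OS(C)(=O)=O | intermediate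
19 | (2S,5S)-2,5-dimethylthiolane | C[C@H]1CC[C@H](C)S1 | intermediate
20 | 3,5-bis(allyloxy)benzyl bromide | BrCc1cc(OCC=C)cc(OCC=C)c1 | intermediate
21 | (2S,5S)-1-[3,5-bis(allyloxy)benzyl]-2,5-dimethylthiolanium tetrafluoroborate | C[C@H]1CC[C@H](C)[S+]1Cc1cc(OCC=C)cc(OCC=C)c1.F[B-](F)(F)F | intermediate
22 | thiolanium benzylide (not isolated) | C[C@H]1CC[C@H](C)[S+]1[CH-]c1cc(OCC=C)cc(OCC=C)c1 | intermediate
23 | para-quinone methide of ring B (not isolated) | COc1cc(C(=O)Cc2cc(OCC=C)cc(OCC=C)c2C=C2C=CC(=O)C=C2OCC=C)ccc1OCC=C | intermediate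
24 | phenoxide–sulfonium zwitterion after 1,6-addition (not isolated) | COc1cc(C(=O)Cc2cc(OCC=C)cc(OCC=C)c2[C@H](c2ccc([O-])cc2OCC=C)[C@@H]([S+]2[C@@H](C)CC[C@@H]2C)c2cc(OCC=C)cc(OCC=C)c2)ccc1OCC=C | intermediate
25 | all-trans 1-aroyl-2,3-diarylindane with free O-4 on ring B (annulation product) | COc1cc(C(=O)[C@@H]2c3cc(OCC=C)cc(OCC=C)c3[C@H](c3ccc(O)cc3OCC=C)[C@H]2c2cc(OCC=C)cc(OCC=C)c2)ccc1OCC=C | intermediate
26 | hepta-O-allyl ketone | COc1cc(C(=O)[C@@H]2c3cc(OCC=C)cc(OCC=C)c3[C@H](c3ccc(OCC=C)cc3OCC=C)[C@H]2c2cc(OCC=C)cc(OCC=C)c2)ccc1OCC=C | intermediate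
27 | hepta-O-allyl carbinol (epimers at the carbinol carbon) | COc1cc(C(O)[C@@H]2c3cc(OCC=C)cc(OCC=C)c3[C@H](c3ccc(OCC=C)cc3OCC=C)[C@H]2c2cc(OCC=C)cc(OCC=C)c2)ccc1OCC=C | intermediate
28 | hepta-O-allyl (E)-alkylidene indane | COc1cc(/C=C2/c3cc(OCC=C)cc(OCC=C)c3[C@H](c3ccc(OCC=C)cc3OCC=C)[C@H]2c2cc(OCC=C)cc(OCC=C)c2)ccc1OCC=C | intermediate
29 | CNP0122890.1 | COc1cc(/C=C2/c3cc(O)cc(O)c3[C@H](c3ccc(O)cc3O)[C@H]2c2cc(O)cc(O)c2)ccc1O | target

Total step count: 20
Longest linear sequence: 12 steps (1, 2, 3, 6, 9, 10, 11, 16, 17, 18, 19, 20)

Steps most likely to fail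

Step 16.
- What may go wrong: C3 may be captured by the enolate oxygen before the ylide arrives. Ring B may close onto C2 with dearomatisation. The sulfide may be lost by β-elimination from the zwitterion. The ylide may discriminate poorly between its faces.
- Fallback: known chemistry, setting out from 4, 2, 10 and 6 and coming back at 28. The five-membered ring is closed by the acid-induced cyclisation of an ortho-styryl diarylcarbinol, a closure established for trans-2,3-diarylindanes of this family, and the enantiomers are separated.
- Michaelis–Arbuzov reaction of 4 with P(OEt)3 gives diethyl [2-bromo-3,5-bis(allyloxy)benzyl]phosphonate F1.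
- MnO2 oxidation of 2 gives 3,5-bis(allyloxy)benzaldehyde F2.
- Horner–Wadsworth–Emmons reaction of the two (KOtBu, THF) gives (E)-2-bromo-3,3',5,5'-tetrakis(allyloxy)stilbene F3.
- Double Williamson allylation of 10 gives 2,4-bis(allyloxy)benzaldehyde F4.
- Bromine–lithium exchange on F3 (n-BuLi, −78 °C) and addition to F4 give the ortho-styryl diarylcarbinol F5.
- p-Toluenesulfonic acid with p-toluenesulfinic acid in CH2Cl2 at −30 °C ionises F5. The cation closes onto the styryl double bond (C2–C3, aryl groups trans), and the C1 cation is captured at sulfur to give the all-trans 1-tosyl-2,3-diarylindane F6.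
- F6 forms as a racemate and is resolved by preparative HPLC on a chiral stationary phase. The enantiomer with C2 and C3 as in 28 is carried on.
- Deprotonation at C1 (n-BuLi, −78 °C), addition to 6 and trapping with benzoyl chloride give the β-benzoyloxy sulfone F7.
- SmI2 in THF–HMPA completes the Julia olefination to 28.

Step 11.
- What may go wrong: the C3 cation may be lost to intramolecular capture by the oxygen of the neighbouring ketone, or the electron-rich sulfone may re-ionise during isolation.
- Fallback: it sets out from 15 and comes back at 16. The C–S bond is made with a thiol, and the oxidation level is adjusted afterwards.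
- 15 with 4-methylbenzenethiol and catalytic camphorsulfonic acid in CH2Cl2 at 0 °C gives the keto sulfide phenol F8. The thiol traps the cation better and less reversibly than sulfinate, and the THP acetal is exchanged in the same operation.
- Oxidation at sulfur with m-chloroperbenzoic acid (2 equiv, CH2Cl2, −20 °C), which is much faster than attack on the allyl groups or the rings, gives 16.

Step 19.
- What may go wrong: the ring A benzylic position may ionise with loss of geometric control, the double bond may migrate into the five-membered ring, or the hindered carbinol may be activated only slowly.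
- Fallback: it sets out from 26 and comes back at 29. The carbinol is avoided altogether.
- KN(SiMe3)2 and PhNTf2 (THF, −78 °C) convert 26 into the (Z)-enol triflate F9, with the small oxygen next to C7–H and ring A on the C2 side.
- Pd(OAc)2/PPh3 with HCO2H and Et3N in DMF at 60 °C replaces the triflate by hydrogen with retention of geometry.
- The same zerovalent palladium–formate system cleaves the seven aryl allyl ethers, so the target 29 is reached directly.

Further compounds
F1 | step 16 | diethyl [2-bromo-3,5-bis(allyloxy)benzyl]phosphonate | CCOP(=O)(Cc1cc(OCC=C)cc(OCC=C)c1Br)OCC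
F2 | step 16 | 3,5-bis(allyloxy)benzaldehyde | O=Cc1cc(OCC=C)cc(OCC=C)c1
F3 | step 16 | (E)-2-bromo-3,3',5,5'-tetrakis(allyloxy)stilbene | C=CCOc1cc(/C=C/c2cc(OCC=C)cc(OCC=C)c2Br)cc(OCC=C)c1
F4 | step 16 | 2,4-bis(allyloxy)benzaldehyde | O=Cc1ccc(OCC=C)cc1OCC=C
F5 | step 16 | ortho-styryl diarylcarbinol (racemic) | OC(c1ccc(OCC=C)cc1OCC=C)c1c(/C=C/c2cc(OCC=C)cc(OCC=C)c2)cc(OCC=C)cc1OCC=C
F6 | step 16 | all-trans 1-tosyl-2,3-diarylindane (made racemic, the enantiomer shown is kept after resolution) | Cc1ccc(S(=O)(=O)[C@@H]2c3cc(OCC=C)cc(OCC=C)c3[C@H](c3ccc(OCC=C)cc3OCC=C)[C@H]2c2cc(OCC=C)cc(OCC=C)c2)cc1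
F7 | step 16 | β-benzoyloxy sulfone (C1 and the carbinol carbon undefined) | COc1cc(C(OC(=O)c2ccccc2)C2(S(=O)(=O)c3ccc(C)cc3)c3cc(OCC=C)cc(OCC=C)c3[C@H](c3ccc(OCC=C)cc3OCC=C)[C@H]2c2cc(OCC=C)cc(OCC=C)c2)ccc1OCC=C
F8 | step 11 | keto sulfide phenol (racemic) | COc1cc(C(=O)Cc2cc(OCC=C)cc(OCC=C)c2C(Sc2ccc(C)cc2)c2ccc(O)cc2OCC=C)ccc1OCC=C
F9 | step 19 | (Z)-enol triflate of 26 | COc1cc(/C(OS(=O)(=O)C(F)(F)F)=C2/c3cc(OCC=C)cc(OCC=C)c3[C@H](c3ccc(OCC=C)cc3OCC=C)[C@H]2c2cc(OCC=C)cc(OCC=C)c2)ccc1OCC=C
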